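1. At 50 °C, your hunch that waiting still pays does not survive the larch run, which is this very flask followed so far.

| flask | starting material | reagent | temperature | remark | time |
|---|---|---|---|---|---|
| larch | 0.015 M | 0.015 M | 50 °C | the very flask that is asked about, followed so far |  |
| maple | 0.0075 M | 0.015 M | 35 °C | run made earlier |  |
| flask | 0.015 M | 0.0150 M | 50 °C |  | 30 h |

| run | time / h | target / % | starting material / % |
|---|---|---|---|
| larch | 5.00 | 61.7 | 26.2 |
| larch | 10.0 | 59.5 | 23.5 |
| larch | 15.0 | 57.0 | 23.3 |
| larch | 20.0 | 56.7 | 16.8 |
| maple | 0.833 | 45.0 | 52.8 |
| maple | 2.00 | 68.0 | 32.4 |
| maple | 4.00 | 80.2 | 17.2 |
| maple | 6.00 | 88.1 | 12.7 |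

(each reading ± 1 percentage point)

- ochre: change nothing and wait 15 h more
- red: at 30 h add reagent, 100% of the amount charged, then wait 15 h
- grey: at 30 h take out 90% of the target then present, then wait 15 h
- amber: at 30 h raise the temperature by 20 K, then wait 15 h

- target that was removed still counts
- the numbers in the tables scatter by 1 percentage point (one standard deviation)
- additions bring no volume worth counting

* target, in percent of the starting material first charged, at 30 h
* the option that brings most further target ("none" if no option brings more than 2 percentage points) (ochre / red / grey / amber / none)
* target present, with what was taken out counted in, in percent of the starting material first charged, after grey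
* target present, with what was taken out counted in, in percent of the starting material first charged, after amber

2. In the larch run, starting material falls by 74 percentage points up to 5.00 h but by 9.4 points in the next 15.0 h, so I take conversion by reagent to have stalled.

3. After the stall, [starting material] + [target] drops by 14 points, while the difference between them shifts by 4.4 points, less. I read this as the two consuming each other, one for one.

4. So I carry the excess, [target] − [starting material] in percent of the charge, a conserved quantity once reagent stops acting. The larch readings average 36 points, and I take that as my floor: where pairing uses up the starting material, [target] stands at about that reading.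

5. The larch readings give a drain on starting material of 0.0296 h⁻¹. Run on to 30 h, that gives 12.5% starting material, and target falls equally, to 52.4%.

6. Going round once more, I scale the drain by mean [target], to 0.0273 h⁻¹. That leaves 12.8% starting material and 52.7% target, which is my number.

7. I choose red, which offers that 12.8% of starting material for conversion to new target. Amber, by my reckoning, stays above 36 points.

8. The forecast says 53% at 30 h, red as best, 52.5% after grey and 30% after amber; of amber it writes “Amber only speeds decay”, and its amber figure stands below my floor.

9. The flask gives 51.6%, red (gain 13 points), 51.1% and 39.9%.

    starting material + reagent → target (k = 170 M⁻¹ h⁻¹, Ea = 49.0 kJ mol⁻¹)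
    2 reagent → side product A (k = 61.0 M⁻¹ h⁻¹, Ea = 72.0 kJ mol⁻¹)
    starting material + target → side product B (k = 3.10 M⁻¹ h⁻¹, Ea = 86.0 kJ mol⁻¹)
    (constants at 50 °C)

Amber's 39.9% stays above the floor. Left alone, the flask has not come to rest at 30.0 h: it holds 13.6% starting material and 51.6% target, a difference of 38 points. At 300 h it holds 0.0846% starting material, 38.1% target and 61.8% side product B, a difference of 38 points. In the neighbour flask, the same flask charged with 0.0037 M reagent, 0% of that reagent stands at 30.0 h and the difference is −55 points, negative, so there target is the partner that stands to be used up, at 8.69% against 63.6% starting material.

The numbers in the tables come from a simulation from invented constants, noise included.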